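**Retrosynthetic overview**
1. Last bond: ring A C-6 to the bridging CH2, by intermolecular Michael addition of dienone 6 to the o-quinone methide released from the Mannich-derived ammonium salt 11.
2. Dienone 6: prenyl from allyl by cross-metathesis; the quaternary stereocentre from a Pd-catalysed asymmetric dearomative allylation of phenol 3, whose free ring position is blocked by chlorine (removed afterwards with Zn).
3. Phenols 3 and 9: Friedel–Crafts butanoylation of 2-methylphloroglucinol and of phloroglucinol, then chlorination (ring A) or selective 4-O-methylation and Mannich aminomethylation (ring B).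
4. Rings: none is built. Both six-membered rings are bought as phloroglucinols; ring A is dearomatised in step 3 and ring B stays aromatic.

The Trost ligand enantiomer that leads to the configuration drawn for 4 is assigned by a test reaction.

**Route**

Step 1
Reactants: 1 2-methylbenzene-1,3,5-triol
Product: 2 1-(2,4,6-trihydroxy-3-methylphenyl)butan-1-one
Conditions: butanoyl chloride (1.05 equiv), AlCl3 (3.5 equiv), PhNO2/CH2Cl2, 0 → 45 °C; ice/1 M HCl
Reagents that add atoms: butanoyl chloride, CCCC(=O)Cl
Why: Friedel–Crafts C-acylation of the very electron-rich triol stops at the mono-ketone because the chelated acyl group deactivates the ring toward a second acylation.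

Step 2
Reactants: 2 1-(2,4,6-trihydroxy-3-methylphenyl)butan-1-one
Product: 3 1-(3-chloro-2,4,6-trihydroxy-5-methylphenyl)butan-1-one
Conditions: SO2Cl2 (1.0 equiv), Et2O, 0 °C → rt
Reagents that add atoms: sulfuryl chloride, ClS(Cl)(=O)=O
Why: Electrophilic aromatic chlorination takes the only free ring position and installs a removable blocking group, so that the later C-allylation cannot occur or repeat at this carbon.

Step 3
Reactants: 3 1-(3-chloro-2,4,6-trihydroxy-5-methylphenyl)butan-1-one
Product: 4 (4S)-2-butanoyl-6-chloro-3,5-dihydroxy-4-methyl-4-(prop-2-en-1-yl)cyclohexa-2,5-dien-1-one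
Conditions: allyl methyl carbonate (1.05 equiv), Pd2(dba)3·CHCl3 (2.5 mol %), DACH-phenyl Trost ligand (7.5 mol %, whichever enantiomer gives (S)-4), Et3N (2 equiv), CH2Cl2, −20 → 0 °C; 1 M HCl work-up
Reagents that add atoms: allyl methyl carbonate, C=CCOC(=O)OC
Why: In this dearomative Tsuji–Trost asymmetric allylic alkylation the soft phenoxide attacks the π-allyl-Pd complex at the methyl-bearing carbon (O-allylation is reversible under Pd(0), the acyl-bearing carbon does not alkylate and the chloro-bearing carbon is deactivated), and the chiral pocket of the ligand selects one enantiotopic face of the planar nucleophile, which sets the quaternary centre.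

Step 4
Reactants: 4 (4S)-2-butanoyl-6-chloro-3,5-dihydroxy-4-methyl-4-(prop-2-en-1-yl)cyclohexa-2,5-dien-1-one
Product: 5 (4R)-2-butanoyl-3,5-dihydroxy-4-methyl-4-(prop-2-en-1-yl)cyclohexa-2,5-dien-1-one
Conditions: Zn dust (5 equiv), AcOH/THF 1:4, 0 °C → rt
Reagents that add atoms: none
Why: Zinc reduction of the 2-chloro-1,3-dione C–Cl bond (α-halo carbonyl dehalogenation) is fast and leaves the alkene, the acyl-enol system and the quaternary centre untouched; the descriptor changes from S to R only through CIP priorities, not through any change in geometry.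

Step 5
Reactants: 5 (4R)-2-butanoyl-3,5-dihydroxy-4-methyl-4-(prop-2-en-1-yl)cyclohexa-2,5-dien-1-one
Product: 6 (4R)-2-butanoyl-3,5-dihydroxy-4-methyl-4-(3-methylbut-2-en-1-yl)cyclohexa-2,5-dien-1-one
Conditions: Grubbs II (5 mol %), 2-methylbut-2-ene/CH2Cl2 1:2, rt → 35 °C, sealed tube
Reagents that add atoms: 2-methylbut-2-ene, CC=C(C)C
Why: Olefin cross-metathesis of the terminal alkene with excess 2-methylbut-2-ene turns allyl into prenyl with loss of propene, the catalyst tolerates the acidic enol, and the mild temperature avoids a Cope shift of the allyl group.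

Step 6
Reactants: 7 benzene-1,3,5-triol
Product: 8 1-(2,4,6-trihydroxyphenyl)butan-1-one
Conditions: butanoyl chloride (1.0 equiv), AlCl3 (3.5 equiv), PhNO2/CH2Cl2, 0 → 45 °C; ice/1 M HCl
Reagents that add atoms: butanoyl chloride, CCCC(=O)Cl
Why: Friedel–Crafts C-acylation of phloroglucinol gives the mono-acyl product because the first chelated acyl group deactivates the ring.

Step 7
Reactants: 8 1-(2,4,6-trihydroxyphenyl)butan-1-one
Product: 9 1-(2,6-dihydroxy-4-methoxyphenyl)butan-1-one
Conditions: Me2SO4 (1.0 equiv), K2CO3 (1.0 equiv), acetone, rt → 40 °C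
Reagents that add atoms: dimethyl sulfate, COS(=O)(=O)OC
Why: In this Williamson-type O-methylation the 4-OH, para to the ketone and not hydrogen-bonded to it, is the most acidic and most accessible hydroxyl, so one equivalent of base and Me2SO4 methylates it selectively.

Step 8
Reactants: 9 1-(2,6-dihydroxy-4-methoxyphenyl)butan-1-one
Product: 10 1-{3-[(dimethylamino)methyl]-2,6-dihydroxy-4-methoxyphenyl}butan-1-one
Conditions: CH2(NMe2)2 (1.0 equiv), EtOH, 0 °C → rt
Reagents that add atoms: N,N,N',N'-tetramethylmethanediamine, CN(C)CN(C)C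
Why: Phenol Mannich aminomethylation occurs at one of the two equivalent free ring positions, and one equivalent of the aminal limits bis-aminomethylation.

Step 9
Reactants: 10 1-{3-[(dimethylamino)methyl]-2,6-dihydroxy-4-methoxyphenyl}butan-1-one
Product: 11 1-(3-butanoyl-2,4-dihydroxy-6-methoxyphenyl)-N,N,N-trimethylmethanaminium iodide
Conditions: MeI (3 equiv), THF, rt, dark; filter the salt
Reagents that add atoms: iodomethane, CI
Why: Menshutkin N-quaternisation converts NMe2 into the neutral leaving group NMe3 so that the quinone methide can later form at room temperature, and without added base the hydrogen-bonded phenols are not methylated.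

Step 10
Reactants: 6 (4R)-2-butanoyl-3,5-dihydroxy-4-methyl-4-(3-methylbut-2-en-1-yl)cyclohexa-2,5-dien-1-one; 11 1-(3-butanoyl-2,4-dihydroxy-6-methoxyphenyl)-N,N,N-trimethylmethanaminium iodide
Product: 13 elaphopilosin A, via o-quinone methide 12 (not isolated)
Conditions: K2CO3 (2.5 equiv), dry MeCN, 0 °C → rt, 11 (1.1 equiv) added slowly; 1 M HCl work-up
Reagents that add atoms: none
Why: Base triggers E1cB loss of NMe3 from 11 to give o-quinone methide 12, and the soft enolate of the vinylogous acid 6 adds through its only free carbon (C-6) in an intermolecular Michael addition that rearomatises ring B; no new stereocentre forms and the quaternary centre is not touched.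

**Compound list**
1 | 2-methylbenzene-1,3,5-triol (2-methylphloroglucinol) | Cc1c(O)cc(O)cc1O | starting material
2 | 1-(2,4,6-trihydroxy-3-methylphenyl)butan-1-one | CCCC(=O)c1c(O)cc(O)c(C)c1O | intermediate
3 | 1-(3-chloro-2,4,6-trihydroxy-5-methylphenyl)butan-1-one | CCCC(=O)c1c(O)c(Cl)c(O)c(C)c1O | intermediate
4 | (4S)-2-butanoyl-6-chloro-3,5-dihydroxy-4-methyl-4-(prop-2-en-1-yl)cyclohexa-2,5-dien-1-one | CCCC(=O)C1=C(O)[C@](C)(CC=C)C(O)=C(Cl)C1=O | intermediate
5 | (4R)-2-butanoyl-3,5-dihydroxy-4-methyl-4-(prop-2-en-1-yl)cyclohexa-2,5-dien-1-one | CCCC(=O)C1=C(O)[C@](C)(CC=C)C(O)=CC1=O | intermediate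
6 | (4R)-2-butanoyl-3,5-dihydroxy-4-methyl-4-(3-methylbut-2-en-1-yl)cyclohexa-2,5-dien-1-one | CCCC(=O)C1=C(O)[C@](C)(CC=C(C)C)C(O)=CC1=O | intermediate
7 | benzene-1,3,5-triol (phloroglucinol) | Oc1cc(O)cc(O)c1 | starting material
8 | 1-(2,4,6-trihydroxyphenyl)butan-1-one | CCCC(=O)c1c(O)cc(O)cc1O | intermediate
9 | 1-(2,6-dihydroxy-4-methoxyphenyl)butan-1-one | CCCC(=O)c1c(O)cc(OC)cc1O | intermediate
10 | 1-{3-[(dimethylamino)methyl]-2,6-dihydroxy-4-methoxyphenyl}butan-1-one | CCCC(=O)c1c(O)cc(OC)c(CN(C)C)c1O | intermediate
11 | 1-(3-butanoyl-2,4-dihydroxy-6-methoxyphenyl)-N,N,N-trimethylmethanaminium iodide | CCCC(=O)c1c(O)cc(OC)c(C[N+](C)(C)C)c1O.[I-] | intermediate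
12 | 2-butanoyl-3-hydroxy-5-methoxy-6-methylidenecyclohexa-2,4-dien-1-one (o-quinone methide) | CCCC(=O)C1=C(O)C=C(OC)C(=C)C1=O | intermediate (not isolated)
13 | elaphopilosin A, (4R)-2-butanoyl-6-[(3-butanoyl-2,4-dihydroxy-6-methoxyphenyl)methyl]-3,5-dihydroxy-4-methyl-4-(3-methylbut-2-en-1-yl)cyclohexa-2,5-dien-1-one | CCCC(=O)C1=C(O)[C@](C)(CC=C(C)C)C(O)=C(Cc2c(OC)cc(O)c(C(=O)CCC)c2O)C1=O | target

**Step count**
Total: 10 steps. Longest linear sequence: 6 steps (steps 1–5 and 10); the ring B branch is steps 6–9.

**Three steps most likely to fail, with fallbacks**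

Step 3 (asymmetric dearomative allylation). The enantiomeric excess is not predictable, some attack at the chloro-bearing carbon is possible, and Pd(0) could re-ionise the product. The fallback sets out from compound 3 and comes back at compound 6, skipping steps 4 and 5. Compound 3 is alkylated without a chiral catalyst using prenyl bromide and NaOMe in MeOH at 0 °C, giving racemic 2-butanoyl-6-chloro-3,5-dihydroxy-4-methyl-4-(3-methylbut-2-en-1-yl)cyclohexa-2,5-dien-1-one F1. Zn/AcOH dechlorination then gives racemic 2-butanoyl-3,5-dihydroxy-4-methyl-4-(3-methylbut-2-en-1-yl)cyclohexa-2,5-dien-1-one F2. The enantiomers of this strong vinylogous acid are separated by preparative chiral SFC, and the (R)-enantiomer is compound 6.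

Step 7 (selective mono-O-methylation). Over-methylation to the 2-hydroxy-4,6-dimethoxy ketone or mixtures of mono-ethers may result. The fallback sets out from compound 8 and comes back at compound 9. Compound 8 is methylated exhaustively (Me2SO4 in excess, K2CO3, acetone, reflux) to 1-(2,4,6-trimethoxyphenyl)butan-1-one F3. The two methoxy groups ortho to the ketone are then cleaved by chelation-controlled demethylation with BCl3 (CH2Cl2, 0 °C → rt), which leaves the para methoxy group and gives 9.

Step 10 (quinone methide Michael coupling). The quinone methide may oligomerise or alkylate the free position of the product's ring B. The fallback reverses the polarity; it sets out from compound 6, uses compound 9 as the nucleophile, and comes back at compound 13. Compound 6 is aminomethylated at its single free carbon with Eschenmoser's salt (Me2N=CH2 iodide, Et3N, CH2Cl2, 0 °C) to give (4R)-2-butanoyl-6-[(dimethylamino)methyl]-3,5-dihydroxy-4-methyl-4-(3-methylbut-2-en-1-yl)cyclohexa-2,5-dien-1-one F4. Warming F4 with 3 equiv of phenol 9 in MeCN at 35–40 °C expels dimethylamine and gives the transient (4S)-2-butanoyl-3-hydroxy-4-methyl-4-(3-methylbut-2-en-1-yl)-6-methylidenecyclohex-2-ene-1,5-dione F5 (same spatial arrangement as 6; the descriptor changes by CIP priorities only). F5 is trapped at C-3 of 9 in a Michael addition to give 13, and excess 9 is recovered.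

**Further compounds**
F1 | step 3 | rac-2-butanoyl-6-chloro-3,5-dihydroxy-4-methyl-4-(3-methylbut-2-en-1-yl)cyclohexa-2,5-dien-1-one | CCCC(=O)C1=C(O)C(C)(CC=C(C)C)C(O)=C(Cl)C1=O
F2 | step 3 | rac-2-butanoyl-3,5-dihydroxy-4-methyl-4-(3-methylbut-2-en-1-yl)cyclohexa-2,5-dien-1-one | CCCC(=O)C1=C(O)C(C)(CC=C(C)C)C(O)=CC1=O
F3 | step 7 | 1-(2,4,6-trimethoxyphenyl)butan-1-one | CCCC(=O)c1c(OC)cc(OC)cc1OC
F4 | step 10 | (4R)-2-butanoyl-6-[(dimethylamino)methyl]-3,5-dihydroxy-4-methyl-4-(3-methylbut-2-en-1-yl)cyclohexa-2,5-dien-1-one | CCCC(=O)C1=C(O)[C@](C)(CC=C(C)C)C(O)=C(CN(C)C)C1=O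
F5 | step 10 | (4S)-2-butanoyl-3-hydroxy-4-methyl-4-(3-methylbut-2-en-1-yl)-6-methylidenecyclohex-2-ene-1,5-dione | CCCC(=O)C1=C(O)[C@](C)(CC=C(C)C)C(=O)C(=C)C1=O
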